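**Target:** (+)-catechin-(4α→8)-(−)-epigallocatechin 3-O-gallate; upper unit 2R,3S,4S (2,3-trans, 3,4-trans), lower unit 2R,3R with the gallate on the lower 3-O.

## Retrosynthetic overview

1. Target ⇒ hydrogenolysis of the two B-ring benzyl ethers of the 3',4'-di-O-benzyl dimer.
2. Dimer ⇒ C4(upper)–C8(lower) bond: a C4-electrophilic catechin unit, masked as a cyclic O4,O5-phenylboronate, plus unprotected (−)-EGCG, which brings rings D–G and the gallate ready-made.
3. Boronate ⇒ three-component [3+3] annulation of phloroglucinol, PhB(OH)2 and a (2R,3S)-aryl glycidic aldehyde: the C4–C4a bond, the dioxaborin ring and the pyran C ring (O1–C2, inversion) form in one operation.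
4. Glycidic aldehyde ⇒ organocatalytic epoxidation of the cinnamaldehyde ⇒ Wittig homologation of 3,4-bis(benzyloxy)benzaldehyde.
5. Ring order: aromatic rings and the F ring are bought; dioxaborin and pyran C ring form together (step 3); the dioxaborin is opened again in the coupling (step 4).

Assumption: (−)-EGCG, phloroglucinol, 3,4-bis(benzyloxy)benzaldehyde, Ph3P=CHCHO, PhB(OH)2 and the (R)-diarylprolinol silyl ether catalyst are bought.

## Route

**Step 1**
Reactants: 1 3,4-bis(benzyloxy)benzaldehyde; 2 (triphenylphosphoranylidene)acetaldehyde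
Product: 3 (E)-3-[3,4-bis(benzyloxy)phenyl]prop-2-enal
Conditions: Ph3P=CHCHO (1.1 equiv), toluene, 80 °C
Reagents that add atoms: (triphenylphosphoranylidene)acetaldehyde, O=CC=P(c1ccccc1)(c1ccccc1)c1ccccc1
Why: Wittig olefination with the stabilised formylmethylene ylide gives the two-carbon homologated E-enal; no stereocentre is formed.

**Step 2**
Reactants: 3 (E)-3-[3,4-bis(benzyloxy)phenyl]prop-2-enal; 4 hydrogen peroxide
Product: 5 (2R,3S)-3-[3,4-bis(benzyloxy)phenyl]oxirane-2-carbaldehyde (trans-epoxide)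
Conditions: (R)-2-{bis[3,5-bis(trifluoromethyl)phenyl](trimethylsilyloxy)methyl}pyrrolidine (10 mol%), 35% aq. H2O2 (1.3 equiv), CH2Cl2, rt; crude product used directly
Reagents that add atoms: hydrogen peroxide, OO
Why: Iminium-catalysed nucleophilic epoxidation (Jørgensen epoxidation): H2O2 adds to Cβ of the E-iminium on the face opposite the bulky diarylsilyloxymethyl group and the enamine closes the trans-epoxide, so the (R)-catalyst (usual steric model) sets both centres as 2R,3S.

**Step 3**
Reactants: 5 (2R,3S)-3-[3,4-bis(benzyloxy)phenyl]oxirane-2-carbaldehyde; 6 phloroglucinol; 7 phenylboronic acid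
Product: 9 3',4'-di-O-benzyl-(2R,3S,4R)-leucocyanidin 4,5-O-phenylboronate, via dioxaborin epoxide 8 (not isolated)
Conditions: phloroglucinol (2 equiv), PhB(OH)2 (1.1 equiv), EtCO2H (20 mol%), 4 Å MS, toluene–THF 4:1, 45 °C; aqueous wash removes surplus phloroglucinol
Reagents that add atoms: phloroglucinol, Oc1cc(O)cc(O)c1; phenylboronic acid, OB(O)c1ccccc1
Why: Proposed new method: a Nagata-type boron-templated ortho-hydroxyalkylation (phenol + aldehyde + PhB(OH)2 → 2-phenyl-4H-1,3,2-benzodioxaborin, a reaction type known also for phloroglucinol) joins C4 to the arene and locks O4/O5 in the dioxaborin so that no second arylation occurs, and the other flanking phenol OH of 8 then opens the aryl-activated epoxide 6-endo at the benzylic carbon with inversion (closest known type: acid-promoted phenol–epoxide closure to 2,3-trans-flavan-3-ols), so C2 becomes R from epoxide C3 (S) and C3 keeps its configuration (descriptor S); C4 is drawn R (all-equatorial) but either epimer serves because C4 is ionised in step 4.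

**Step 4**
Reactants: 9 3',4'-di-O-benzyl-(2R,3S,4R)-leucocyanidin 4,5-O-phenylboronate; 10 (−)-epigallocatechin 3-O-gallate
Product: 12 3',4'-di-O-benzyl-catechin-(4α→8)-epigallocatechin 3-O-gallate, via ortho-quinone methide 11 (not isolated)
Conditions: EGCG (4 equiv, surplus recovered), 0.1 M aq. HCl–1,4-dioxane 1:1, 30 °C; Sephadex LH-20
Reagents that add atoms: (−)-epigallocatechin 3-O-gallate, O=C(O[C@@H]1Cc2c(O)cc(O)cc2O[C@@H]1c1cc(O)c(O)c(O)c1)c1cc(O)c(O)c(O)c1
Why: Acid cleaves the benzylic C4–O–B bond to the A-ring quinone methide/C4 cation, which alkylates the phloroglucinol-type D ring of EGCG at C8 (Friedel–Crafts, biomimetic interflavan condensation) anti to the 3-OH, setting C4 as S (3,4-trans); surplus EGCG suppresses oligomers and the 4→6 isomer is removed by chromatography.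

**Step 5**
Reactants: 12 3',4'-di-O-benzyl-catechin-(4α→8)-epigallocatechin 3-O-gallate
Product: 13 catechin-(4α→8)-epigallocatechin 3-O-gallate
Conditions: H2 (1 atm), 20% Pd(OH)2/C, THF–MeOH–H2O 20:20:1, rt
Reagents that add atoms: none
Why: Catalytic hydrogenolysis removes the two aryl benzyl ethers while the gallate ester, the pyran C–O bonds and the interflavan bond survive under these mild conditions; no stereocentre is touched.

## Compound list

1 | 3,4-bis(benzyloxy)benzaldehyde | O=Cc1ccc(OCc2ccccc2)c(OCc2ccccc2)c1 | starting material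
2 | (triphenylphosphoranylidene)acetaldehyde | O=CC=P(c1ccccc1)(c1ccccc1)c1ccccc1 | starting material
3 | (E)-3-[3,4-bis(benzyloxy)phenyl]prop-2-enal | O=C/C=C/c1ccc(OCc2ccccc2)c(OCc2ccccc2)c1 | intermediate
4 | hydrogen peroxide | OO | starting material
5 | (2R,3S)-3-[3,4-bis(benzyloxy)phenyl]oxirane-2-carbaldehyde | O=C[C@@H]1O[C@H]1c1ccc(OCc2ccccc2)c(OCc2ccccc2)c1 | intermediate
6 | phloroglucinol (benzene-1,3,5-triol) | Oc1cc(O)cc(O)c1 | starting material
7 | phenylboronic acid | OB(O)c1ccccc1 | starting material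
8 | 4-{trans-3-[3,4-bis(benzyloxy)phenyl]oxiran-2-yl}-2-phenyl-4H-1,3,2-benzodioxaborine-5,7-diol (epoxide configuration as in 5; not isolated) | c1ccc(cc1)B1O[C@H](c2c(O1)cc(O)cc2O)[C@@H]1O[C@H]1c1ccc(OCc2ccccc2)c(OCc2ccccc2)c1 | intermediate
9 | (2R,3S,4R)-2-[3,4-bis(benzyloxy)phenyl]flavan-3,4,5,7-tetrol with O4 and O5 bridged by B–Ph (3',4'-di-O-benzyl-leucocyanidin 4,5-O-phenylboronate; free 3-OH and 7-OH) | c1ccc(cc1)B1O[C@@H]2c3c(O1)cc(O)cc3O[C@H](c3ccc(OCc4ccccc4)c(OCc4ccccc4)c3)[C@H]2O | intermediate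
10 | (−)-epigallocatechin 3-O-gallate, (2R,3R) | O=C(O[C@@H]1Cc2c(O)cc(O)cc2O[C@@H]1c1cc(O)c(O)c(O)c1)c1cc(O)c(O)c(O)c1 | starting material
11 | (2R,3S)-2-[3,4-bis(benzyloxy)phenyl]-3,7-dihydroxy-2,3-dihydro-5H-chromen-5-one (A-ring ortho-quinone methide, C4=C4a; not isolated) | O=C1C=C(O)C=C2O[C@H](c3ccc(OCc4ccccc4)c(OCc4ccccc4)c3)[C@@H](O)C=C12 | intermediate
12 | 3',4'-di-O-benzyl-catechin-(4α→8)-epigallocatechin 3-O-gallate; upper 2R,3S,4S, lower 2R,3R | O=C(O[C@@H]1Cc2c(O)cc(O)c([C@@H]3c4c(O)cc(O)cc4O[C@H](c4ccc(OCc5ccccc5)c(OCc5ccccc5)c4)[C@H]3O)c2O[C@@H]1c1cc(O)c(O)c(O)c1)c1cc(O)c(O)c(O)c1 | intermediate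
13 | catechin-(4α→8)-epigallocatechin 3-O-gallate; upper 2R,3S,4S, lower 2R,3R | O=C(O[C@@H]1Cc2c(O)cc(O)c([C@@H]3c4c(O)cc(O)cc4O[C@H](c4ccc(O)c(O)c4)[C@H]3O)c2O[C@@H]1c1cc(O)c(O)c(O)c1)c1cc(O)c(O)c(O)c1 | target

## Summary

Total step count: 5. Longest linear sequence: 5 (1 → 3 → 5 → 9 → 12 → 13).

Steps most likely to fail:

**Step 3** (untested three-component annulation). Phloroglucinol may open the epoxide intermolecularly at the benzylic carbon, further condensations on the A ring may occur, or closure may go 5-exo. The fallback sets out from 10 and comes back at 13. The C4 electrophile is taken from the chiral pool instead of being built: purchased (+)-taxifolin is reduced with NaBH4 in EtOH to (2R,3S,4R)-2-(3,4-dihydroxyphenyl)chromane-3,4,5,7-tetrol F1 (2,3-trans-3,4-trans leucocyanidin). This unprotected flavan-3,4-diol is condensed with 10 (4 equiv) in 0.1 M aq. HCl–dioxane, which gives 13 directly without protecting groups or hydrogenolysis.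

**Step 4** (protic coupling). Risks are 4→6 regioisomer, oligomers from the free A ring of the upper unit, and slow boronate cleavage.

**Step 2** (epoxidation of an electron-rich enal; labile aryl glycidic aldehyde). The fallback sets out from 3 and comes back at 5. Luche reduction (NaBH4, CeCl3, MeOH) gives (E)-3-[3,4-bis(benzyloxy)phenyl]prop-2-en-1-ol F2. Sharpless asymmetric epoxidation (Ti(OiPr)4, L-(+)-DET, TBHP, 4 Å MS, CH2Cl2, −20 °C) gives [(2S,3S)-3-[3,4-bis(benzyloxy)phenyl]oxiran-2-yl]methanol F3. Parikh–Doering oxidation (SO3·pyridine, DMSO, iPr2NEt) then delivers 5, which has the same spatial arrangement.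

## Further compounds

F1 | step 3 | (2R,3S,4R)-2-(3,4-dihydroxyphenyl)chromane-3,4,5,7-tetrol | O[C@@H]1c2c(O)cc(O)cc2O[C@H](c2ccc(O)c(O)c2)[C@H]1O
F2 | step 2 | (E)-3-[3,4-bis(benzyloxy)phenyl]prop-2-en-1-ol | OC/C=C/c1ccc(OCc2ccccc2)c(OCc2ccccc2)c1
F3 | step 2 | [(2S,3S)-3-[3,4-bis(benzyloxy)phenyl]oxiran-2-yl]methanol | OC[C@@H]1O[C@H]1c1ccc(OCc2ccccc2)c(OCc2ccccc2)c1
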